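Two forward constants are read here: kL, the inverse time constant of X → L + D, and kQ, which acts through X + Z → Q as a pseudo-first-order inverse time constant kQ·Z that shrinks as Z is spent. Their quotient Z* = kL/kQ gives the selectivity S = Z*/Z, the forward rate of L over the rate of Q.

| flask | X | Z | remark | time |
|---|---|---|---|---|
| dusk | 20 mM | 7.9 mM | run made earlier |  |
| noon | 20 mM | 8.1 mM | run made earlier |  |
| north-west | 20 mM | 10.0 mM |  | 4.0 d |
| south-east | 20 mM | 13.0 mM |  | 4.0 d |

| run | time / d | L / % | X / % |
|---|---|---|---|
| dusk | 0.250 | 4.6 | 91.0 |
| dusk | 0.625 | 10.7 | 79.6 |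
| dusk | 1.25 | 19.5 | 63.8 |
| dusk | 2.08 | 28.6 | 51.9 |
| dusk | 3.00 | 35.8 | 39.9 |
| noon | 0.250 | 4.2 | 90.3 |
| noon | 0.625 | 10.5 | 79.1 |
| noon | 1.25 | 19.9 | 64.4 |
| noon | 2.08 | 28.3 | 50.9 |
| noon | 3.00 | 36.3 | 39.7 |

(readings scatter by 0.5 percentage points)

- the numbers in the tables scatter with a standard deviation of 0.5 percentage points
- reactions considered so far: X <-> L + D; X + Z -> Q

- which of these there is most of at the end, counted by the X in it, north-west (L / X)
- which of these there is most of at the end, counted by the X in it, south-east (L / X)
- amount of the one of these that there is most of at the end, in percent of the X charged, north-west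
- amount of the one of these that there is most of at the end, in percent of the X charged, south-east

Take Q as what is missing from X and L. At 0.625 d, L over Q times the charged Z reads 8.71 mM in the dusk run and 8.18 mM in the noon run. So Z*, the crossover concentration at which the forward rates of both branches are equal, reads 8.45 mM.

The dusk run, charged below this reading of Z*, starts by it at S = 1.07, with L forming faster than Q. North-west looks nearly the same, but its Z charge lies above Z*, so by this reading it starts at S = 0.845 with Q forming faster. Each Q spends one Z, so S climbs, and by this estimate north-west reaches one after Q worth 7.77% of the X charged. South-east needs 22.8%, so this reckoning commits to less L there than in north-west. It also puts L ahead of X in both, since dusk X stood 4.1 percentage points above L at 3.00 d, down from 23 points at 2.08 d, and both new flasks run longer.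

The forecast, stepping by hand, agrees: “L leads in both runs”, with 39% of L in north-west and 36% of L in south-east.

    X ⇌ L + D (K = 0.0380 M, k = 2.30 × 10⁻⁶ s⁻¹)
    X + Z → Q (k = 2.80 × 10⁻⁴ M⁻¹ s⁻¹)

At 4.0 d, north-west holds 39.3% L against 28.5% X, and south-east 36.4% against 23.7%. In north-west, the forward rate of X into L over that of X into Q is 1.3 at 1.28 d and 2.3 at 4.00 d, while Z*/Z, with 35.6% of the Z charge left, gives 2.37. In the neighbour flask, north-west with 80 mM of X, Z* puts S at one after Q worth 1.94% of the X charged, Z falls to 0.67% of its charge, and X ends at 48.6% against 39.0% of L.

Readings and results were computed for substances that don't exist, noise included.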